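**Retrosynthetic overview**

1. Target ⇐ tris(benzyl ether) (global hydrogenolysis); its 1,3-diol ⇐ anti vinyl carbinol (C9″–OH by oxidative cleavage of the vinyl group).
2. C7″–C8″ ⇐ catalytic anti-selective (α-aryl)allylation joining a C5-propynyl lactone with O-benzylvanillyl alcohol; propynyl ⇐ aryl bromide (Sonogashira).
3. The γ-lactone is the only ring made (the three benzene rings are bought). It is closed in the order of lignan biosynthesis: oxidative 8–8′ coupling first, then reduction to the 9′-hydroxy seco stage, then C9–O closure and equilibration to trans.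
4. C8–C8′ ⇐ oxidative heterocoupling of two C6C3 enolates: a 5-bromodihydroferuloyl oxazolidinone (the auxiliary takes the role of the dirigent protein and sets C8′) and benzyl O-benzyldihydroferulate (its carboxyl becomes the lactone C=O, so ring A ends up α and ring B β).
5. C6C3 units ⇐ 5-bromovanillin + Meldrum's acid, and dihydroferulic acid.

Assumption: the ligand antipode named in step 8 is taken to give the (1R) carbinol; this sense is assigned by analogy and must be checked on a model, and the mirror-image ligand is used if it proves opposite. Locants: C7–C9 ring A unit, C7′–C9′ ring B unit, C7″–C9″ side chain.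

**Route**

Step 1
Reactants: 1 5-bromovanillin (3-bromo-4-hydroxy-5-methoxybenzaldehyde); 2 benzyl bromide
Product: 3 4-(benzyloxy)-3-bromo-5-methoxybenzaldehyde
Conditions: BnBr (1.1 equiv), K2CO3, DMF, rt
Reagents that add atoms: benzyl bromide (2), BrCc1ccccc1
Why: Williamson ether synthesis (SN2 of the phenoxide on benzyl bromide) masks the phenol for the enolate and oxidation chemistry until the last step.

Step 2
Reactants: 3 4-(benzyloxy)-3-bromo-5-methoxybenzaldehyde; 4 Meldrum's acid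
Product: 7 3-[4-(benzyloxy)-3-bromo-5-methoxyphenyl]propanoic acid, via arylidene Meldrum's acid 5 (not isolated), via benzyl Meldrum's acid 6 (not isolated)
Conditions: HCO2H/Et3N (5:2), 95 °C
Reagents that add atoms: Meldrum's acid (4), CC1(C)OC(=O)CC(=O)O1
Why: Reductive Knoevenagel sequence in triethylammonium formate (Knoevenagel condensation, conjugate hydride transfer from formate, ring opening with loss of acetone and CO2) gives the saturated C6C3 acid in one flask without touching the aryl bromide or the benzyl ether.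

Step 3
Reactants: 7 3-[4-(benzyloxy)-3-bromo-5-methoxyphenyl]propanoic acid; 8 (S)-4-benzyl-1,3-oxazolidin-2-one
Product: 10 (4S)-4-benzyl-3-{3-[4-(benzyloxy)-3-bromo-5-methoxyphenyl]propanoyl}-1,3-oxazolidin-2-one, via mixed pivalic anhydride 9 (not isolated)
Conditions: t-BuCOCl, Et3N, THF, −20 °C; then 8, LiCl, rt
Reagents that add atoms: (S)-4-benzyl-1,3-oxazolidin-2-one (8), O=C1OC[C@H](Cc2ccccc2)N1
Why: N-Acylation of the Evans auxiliary through the mixed pivalic anhydride works because the LiCl/Et3N-activated oxazolidinone attacks the less hindered acyl carbon.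

Step 4
Reactants: 11 dihydroferulic acid (3-(4-hydroxy-3-methoxyphenyl)propanoic acid); 2 benzyl bromide
Product: 12 benzyl 3-[4-(benzyloxy)-3-methoxyphenyl]propanoate
Conditions: BnBr (2.2 equiv), K2CO3, DMF, 60 °C
Reagents that add atoms: benzyl bromide (2), BrCc1ccccc1
Why: Double SN2 alkylation (Williamson ether synthesis and carboxylate alkylation) converts the phenol and the acid into benzyl derivatives in one operation.

Step 5
Reactants: 10 (4S)-4-benzyl-3-{3-[4-(benzyloxy)-3-bromo-5-methoxyphenyl]propanoyl}-1,3-oxazolidin-2-one; 12 benzyl 3-[4-(benzyloxy)-3-methoxyphenyl]propanoate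
Product: 15 benzyl (3R)-4-[(4S)-4-benzyl-2-oxo-1,3-oxazolidin-3-yl]-3-[4-(benzyloxy)-3-bromo-5-methoxybenzyl]-2-[4-(benzyloxy)-3-methoxybenzyl]-4-oxobutanoate (both C2 epimers), via lithium enolate of the imide 13 (not isolated), via lithium enolate of the ester 14 (not isolated)
Conditions: 12 (2 equiv), LiN(i-Pr)2 (3.1 equiv), THF, −78 °C; then Fe(acac)3 (trivalent iron, 3.2 equiv), −78 °C to rt
Reagents that add atoms: none
Why: Oxidative enolate heterocoupling, in which Fe(acac)3 takes one electron from the mixed lithium enolate aggregate and the imide-derived α-radical joins the ester enolate at C8–C8′ (the bond that two C6C3 radicals form in lignan biosynthesis), makes the new bond on the face of the chelated (Z)-enolate opposite the auxiliary benzyl group so that C8′ is R, while the uncontrolled ester-side centre C8 is corrected in step 6 and minor C8′ epimers, being diastereomers, are removed on silica.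

Step 6
Reactants: 15 benzyl (3R)-4-[(4S)-4-benzyl-2-oxo-1,3-oxazolidin-3-yl]-3-[4-(benzyloxy)-3-bromo-5-methoxybenzyl]-2-[4-(benzyloxy)-3-methoxybenzyl]-4-oxobutanoate (both C2 epimers)
Product: 18 (3R,4R)-4-[4-(benzyloxy)-3-bromo-5-methoxybenzyl]-3-[4-(benzyloxy)-3-methoxybenzyl]dihydrofuran-2(3H)-one (trans), via hydroxy ester 16 (not isolated), via cis-lactone 17 (not isolated)
Conditions: LiBH4 (1.2 equiv), MeOH (1.2 equiv), THF, 0 °C; aq NH4Cl; then DBU (0.3 equiv), toluene, 60 °C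
Reagents that add atoms: none
Why: Chemoselective hydride reduction of the N-acyl oxazolidinone (more electrophilic than the benzyl ester) frees the C9′ alcohol, which lactonises onto the C9 ester at the same seco-stage C9–O bond that closes the matairesinol lactone in the plant, and base-mediated epimerisation of the enolisable C3 then gives the more stable trans (3R,4R) lactone while C4 stays R.

Step 7
Reactants: 18 (3R,4R)-4-[4-(benzyloxy)-3-bromo-5-methoxybenzyl]-3-[4-(benzyloxy)-3-methoxybenzyl]dihydrofuran-2(3H)-one; 19 propyne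
Product: 20 (3R,4R)-3-[4-(benzyloxy)-3-methoxybenzyl]-4-[4-(benzyloxy)-3-methoxy-5-(prop-1-yn-1-yl)benzyl]dihydrofuran-2(3H)-one
Conditions: propyne (5 equiv), PdCl2(MeCN)2 (divalent palladium, 3 mol%), XPhos (9 mol%), Cs2CO3, MeCN, 70 °C, sealed tube
Reagents that add atoms: propyne (19), CC#C
Why: Copper-free Sonogashira coupling (oxidative addition of the electron-rich aryl bromide to XPhos-ligated zerovalent palladium, carbonate-assisted alkynyl transfer, reductive elimination) installs the C5 carbon handle, and the lactone stays trans because that is its equilibrium configuration under the mild base.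

Step 8
Reactants: 20 (3R,4R)-3-[4-(benzyloxy)-3-methoxybenzyl]-4-[4-(benzyloxy)-3-methoxy-5-(prop-1-yn-1-yl)benzyl]dihydrofuran-2(3H)-one; 21 4-(benzyloxy)-3-methoxybenzyl alcohol
Product: 22 (3R,4R)-3-[4-(benzyloxy)-3-methoxybenzyl]-4-{4-(benzyloxy)-3-[(1R,2S)-1-[4-(benzyloxy)-3-methoxyphenyl]-1-hydroxybut-3-en-2-yl]-5-methoxybenzyl}dihydrofuran-2(3H)-one
Conditions: 21 (2 equiv), H2Ru(CO)(PPh3)3 (divalent ruthenium, 5 mol%), (S)-1-[(R)-2-(dicyclohexylphosphino)ferrocenyl]ethyldi-tert-butylphosphine (5 mol%), 2,4,6-triisopropylbenzenesulfonic acid (5 mol%), Bu4NI (10 mol%), THF, 95 °C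
Reagents that add atoms: 4-(benzyloxy)-3-methoxybenzyl alcohol (21), COc1cc(CO)ccc1OCc1ccccc1
Why: Redox-triggered carbonyl (α-aryl)allylation by transfer hydrogenation, in which the ruthenium hydride dehydrogenates 21 to its aldehyde, isomerises the aryl propyne to the aryl allene and hydrometalates it, lets the (E)-σ-allylruthenium add through a closed chair transition state that places aryl and hydroxyl anti, while the Josiphos ligand sets the (1R) carbinol centre (and with it 2S) independently of the remote lactone centres.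

Step 9
Reactants: 22 (3R,4R)-3-[4-(benzyloxy)-3-methoxybenzyl]-4-{4-(benzyloxy)-3-[(1R,2S)-1-[4-(benzyloxy)-3-methoxyphenyl]-1-hydroxybut-3-en-2-yl]-5-methoxybenzyl}dihydrofuran-2(3H)-one
Product: 25 (3R,4R)-3-[4-(benzyloxy)-3-methoxybenzyl]-4-{4-(benzyloxy)-3-[(1R,2R)-1-[4-(benzyloxy)-3-methoxyphenyl]-1,3-dihydroxypropan-2-yl]-5-methoxybenzyl}dihydrofuran-2(3H)-one, via ozonide 23 (not isolated), via hydroxy aldehyde 24 (not isolated)
Conditions: O3, CH2Cl2, −78 °C (Sudan Red 7B end point); then NaBH4, MeOH, −78 to 0 °C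
Reagents that add atoms: ozone, [O-][O+]=O
Why: Ozonolysis with reductive work-up succeeds because the terminal vinyl group reacts with ozone far faster than the alkoxyarenes and NaBH4 reduces the ozonide through the aldehyde to the primary alcohol in the cold before the enolisable C8″ can epimerise, so both side-chain centres keep their geometry (2S becomes 2R only by the change in CIP priorities) and the γ-lactone is not reduced at 0 °C.

Step 10
Reactants: 25 (3R,4R)-3-[4-(benzyloxy)-3-methoxybenzyl]-4-{4-(benzyloxy)-3-[(1R,2R)-1-[4-(benzyloxy)-3-methoxyphenyl]-1,3-dihydroxypropan-2-yl]-5-methoxybenzyl}dihydrofuran-2(3H)-one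
Product: 26 (3R,4R)-4-{3-[(1R,2R)-1,3-dihydroxy-1-(4-hydroxy-3-methoxyphenyl)propan-2-yl]-4-hydroxy-5-methoxybenzyl}-3-(4-hydroxy-3-methoxybenzyl)dihydrofuran-2(3H)-one (CNP0109231.2)
Conditions: H2 (1 atm), 10% Pd/C, EtOAc/EtOH, rt
Reagents that add atoms: none
Why: Catalytic hydrogenolysis cleaves the three aryl benzyl ethers much faster than the secondary benzylic alcohol under neutral conditions and touches no stereocentre.

**Compound list**

1 | 5-bromovanillin (3-bromo-4-hydroxy-5-methoxybenzaldehyde) | COc1cc(C=O)cc(Br)c1O | starting material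
2 | benzyl bromide | BrCc1ccccc1 | starting material
3 | 4-(benzyloxy)-3-bromo-5-methoxybenzaldehyde | COc1cc(C=O)cc(Br)c1OCc1ccccc1 | intermediate
4 | Meldrum's acid (2,2-dimethyl-1,3-dioxane-4,6-dione) | CC1(C)OC(=O)CC(=O)O1 | starting material
5 | 5-[4-(benzyloxy)-3-bromo-5-methoxybenzylidene]-2,2-dimethyl-1,3-dioxane-4,6-dione | COc1cc(C=C2C(=O)OC(C)(C)OC2=O)cc(Br)c1OCc1ccccc1 | intermediate
6 | 5-[4-(benzyloxy)-3-bromo-5-methoxybenzyl]-2,2-dimethyl-1,3-dioxane-4,6-dione | COc1cc(CC2C(=O)OC(C)(C)OC2=O)cc(Br)c1OCc1ccccc1 | intermediate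
7 | 3-[4-(benzyloxy)-3-bromo-5-methoxyphenyl]propanoic acid | COc1cc(CCC(=O)O)cc(Br)c1OCc1ccccc1 | intermediate
8 | (S)-4-benzyl-1,3-oxazolidin-2-one | O=C1OC[C@H](Cc2ccccc2)N1 | starting material
9 | 3-[4-(benzyloxy)-3-bromo-5-methoxyphenyl]propanoic pivalic anhydride | COc1cc(CCC(=O)OC(=O)C(C)(C)C)cc(Br)c1OCc1ccccc1 | intermediate
10 | (4S)-4-benzyl-3-{3-[4-(benzyloxy)-3-bromo-5-methoxyphenyl]propanoyl}-1,3-oxazolidin-2-one | COc1cc(CCC(=O)N2C(=O)OC[C@@H]2Cc2ccccc2)cc(Br)c1OCc1ccccc1 | intermediate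
11 | dihydroferulic acid (3-(4-hydroxy-3-methoxyphenyl)propanoic acid) | COc1cc(CCC(=O)O)ccc1O | starting material
12 | benzyl 3-[4-(benzyloxy)-3-methoxyphenyl]propanoate | COc1cc(CCC(=O)OCc2ccccc2)ccc1OCc1ccccc1 | intermediate
13 | lithium (Z)-enolate of imide 10 | [Li]O/C(=C\Cc1cc(OC)c(OCc2ccccc2)c(Br)c1)N1C(=O)OC[C@@H]1Cc1ccccc1 | intermediate
14 | lithium enolate of ester 12 | [Li]OC(=CCc1ccc(OCc2ccccc2)c(OC)c1)OCc1ccccc1 | intermediate
15 | benzyl (3R)-4-[(4S)-4-benzyl-2-oxo-1,3-oxazolidin-3-yl]-3-[4-(benzyloxy)-3-bromo-5-methoxybenzyl]-2-[4-(benzyloxy)-3-methoxybenzyl]-4-oxobutanoate (both C2 epimers) | COc1cc(C[C@@H](C(=O)N2C(=O)OC[C@@H]2Cc2ccccc2)C(Cc2ccc(OCc3ccccc3)c(OC)c2)C(=O)OCc2ccccc2)cc(Br)c1OCc1ccccc1 | intermediate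
16 | benzyl (3R)-3-[4-(benzyloxy)-3-bromo-5-methoxybenzyl]-2-[4-(benzyloxy)-3-methoxybenzyl]-4-hydroxybutanoate (both C2 epimers) | COc1cc(C[C@@H](CO)C(Cc2ccc(OCc3ccccc3)c(OC)c2)C(=O)OCc2ccccc2)cc(Br)c1OCc1ccccc1 | intermediate
17 | (3S,4R)-4-[4-(benzyloxy)-3-bromo-5-methoxybenzyl]-3-[4-(benzyloxy)-3-methoxybenzyl]dihydrofuran-2(3H)-one (cis) | COc1cc(C[C@@H]2C(=O)OC[C@@H]2Cc2cc(OC)c(OCc3ccccc3)c(Br)c2)ccc1OCc1ccccc1 | intermediate
18 | (3R,4R)-4-[4-(benzyloxy)-3-bromo-5-methoxybenzyl]-3-[4-(benzyloxy)-3-methoxybenzyl]dihydrofuran-2(3H)-one (trans) | COc1cc(C[C@H]2C(=O)OC[C@@H]2Cc2cc(OC)c(OCc3ccccc3)c(Br)c2)ccc1OCc1ccccc1 | intermediate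
19 | propyne | CC#C | starting material
20 | (3R,4R)-3-[4-(benzyloxy)-3-methoxybenzyl]-4-[4-(benzyloxy)-3-methoxy-5-(prop-1-yn-1-yl)benzyl]dihydrofuran-2(3H)-one | COc1cc(C[C@H]2C(=O)OC[C@@H]2Cc2cc(OC)c(OCc3ccccc3)c(C#CC)c2)ccc1OCc1ccccc1 | intermediate
21 | 4-(benzyloxy)-3-methoxybenzyl alcohol | COc1cc(CO)ccc1OCc1ccccc1 | starting material
22 | (3R,4R)-3-[4-(benzyloxy)-3-methoxybenzyl]-4-{4-(benzyloxy)-3-[(1R,2S)-1-[4-(benzyloxy)-3-methoxyphenyl]-1-hydroxybut-3-en-2-yl]-5-methoxybenzyl}dihydrofuran-2(3H)-one | COc1cc(C[C@H]2C(=O)OC[C@@H]2Cc2cc(OC)c(OCc3ccccc3)c([C@H](C=C)[C@@H](O)c3ccc(OCc4ccccc4)c(OC)c3)c2)ccc1OCc1ccccc1 | intermediate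
23 | ozonide of 22 (vinyl group as 1,2,4-trioxolan-3-yl; other centres as in 22; trioxolane carbon unassigned) | COc1cc(C[C@H]2C(=O)OC[C@@H]2Cc2cc(OC)c(OCc3ccccc3)c([C@H](C5OCOO5)[C@@H](O)c3ccc(OCc4ccccc4)c(OC)c3)c2)ccc1OCc1ccccc1 | intermediate
24 | hydroxy aldehyde from 22 (vinyl group replaced by formyl; other centres unchanged in space) | COc1cc(C[C@H]2C(=O)OC[C@@H]2Cc2cc(OC)c(OCc3ccccc3)c([C@H](C=O)[C@@H](O)c3ccc(OCc4ccccc4)c(OC)c3)c2)ccc1OCc1ccccc1 | intermediate
25 | (3R,4R)-3-[4-(benzyloxy)-3-methoxybenzyl]-4-{4-(benzyloxy)-3-[(1R,2R)-1-[4-(benzyloxy)-3-methoxyphenyl]-1,3-dihydroxypropan-2-yl]-5-methoxybenzyl}dihydrofuran-2(3H)-one | COc1cc(C[C@H]2C(=O)OC[C@@H]2Cc2cc(OC)c(OCc3ccccc3)c([C@H](CO)[C@@H](O)c3ccc(OCc4ccccc4)c(OC)c3)c2)ccc1OCc1ccccc1 | intermediate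
26 | (3R,4R)-4-{3-[(1R,2R)-1,3-dihydroxy-1-(4-hydroxy-3-methoxyphenyl)propan-2-yl]-4-hydroxy-5-methoxybenzyl}-3-(4-hydroxy-3-methoxybenzyl)dihydrofuran-2(3H)-one | COc1cc(C[C@H]2C(=O)OC[C@@H]2Cc2cc(OC)c(O)c([C@H](CO)[C@@H](O)c3ccc(O)c(OC)c3)c2)ccc1O | target

**Step count**

Total step count: 10. Longest linear sequence: 9 steps (1, 2, 3, 5, 6, 7, 8, 9, 10).

**Steps most likely to fail, with fallbacks**

Step 5 (homodimers of 10 and 12, moderate yield, incomplete face control at C8′). The fallback sets out from 10 and comes back at 18. The sodium enolate of 10 (NaN(SiMe3)2, THF, −78 °C) is alkylated with benzyl bromoacetate to the succinate imide F1; this is an Evans alkylation with the same facial sense, so the centre is again R. LiBH4 (THF, 0 °C) reduces the imide to the hydroxy ester F2, which closes to the (R)-β-benzyl lactone F3. Its lithium enolate (LiN(SiMe3)2, THF, −78 °C) is alkylated anti to the C4 substituent with the benzyl bromide F4 (made from 21 with PBr3), which gives trans-18 directly.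

Step 8 (an ortho-alkoxy aryl propyne is an untested substrate; the level and sense of induction are uncertain). The fallback sets out from 18 and comes back at 22. Stille coupling of 18 with tributyl(vinyl)stannane (Pd(PPh3)4, zerovalent palladium, toluene, 100 °C) gives the styrene F5. Cross-metathesis with allylboronic acid pinacol ester (second-generation Hoveyda–Grubbs catalyst, CH2Cl2, 40 °C) gives the (E)-cinnamyl boronate F6. Allylboration of the aldehyde F7 (21 oxidised with MnO2) under a chiral phosphoric acid (the antipode of 3,3′-bis(2,4,6-triisopropylphenyl)-BINOL hydrogen phosphate that gives the 1R carbinol; toluene, −30 °C) goes through the chair transition state of the (E)-boronate and gives anti-22.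

Step 9 (ozone against three electron-rich arenes; the α-aryl-β-hydroxy aldehyde can epimerise or undergo retro-aldol cleavage). The fallback sets out from 22 and comes back at 25. Dihydroxylation of the vinyl group (OsO4 cat., N-methylmorpholine N-oxide, acetone/H2O, rt) gives the triol F8, which can be isolated and purified. NaIO4 (THF/pH 7 buffer, 0 °C) cleaves its only vicinal diol to the hydroxy aldehyde 24, and NaBH4 added to the same flask gives 25.

**Further compounds**

F1 | step 5 | benzyl (3R)-4-[(4S)-4-benzyl-2-oxo-1,3-oxazolidin-3-yl]-3-[4-(benzyloxy)-3-bromo-5-methoxybenzyl]-4-oxobutanoate | COc1cc(C[C@H](CC(=O)OCc2ccccc2)C(=O)N2C(=O)OC[C@@H]2Cc2ccccc2)cc(Br)c1OCc1ccccc1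
F2 | step 5 | benzyl (3R)-3-[4-(benzyloxy)-3-bromo-5-methoxybenzyl]-4-hydroxybutanoate | COc1cc(C[C@H](CC(=O)OCc2ccccc2)CO)cc(Br)c1OCc1ccccc1
F3 | step 5 | (4R)-4-[4-(benzyloxy)-3-bromo-5-methoxybenzyl]dihydrofuran-2(3H)-one | COc1cc(C[C@@H]2CC(=O)OC2)cc(Br)c1OCc1ccccc1
F4 | step 5 | 4-(benzyloxy)-3-methoxybenzyl bromide | COc1cc(CBr)ccc1OCc1ccccc1
F5 | step 8 | (3R,4R)-3-[4-(benzyloxy)-3-methoxybenzyl]-4-[4-(benzyloxy)-3-methoxy-5-vinylbenzyl]dihydrofuran-2(3H)-one | COc1cc(C[C@H]2C(=O)OC[C@@H]2Cc2cc(OC)c(OCc3ccccc3)c(C=C)c2)ccc1OCc1ccccc1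
F6 | step 8 | (3R,4R)-3-[4-(benzyloxy)-3-methoxybenzyl]-4-{4-(benzyloxy)-3-methoxy-5-[(E)-3-(4,4,5,5-tetramethyl-1,3,2-dioxaborolan-2-yl)prop-1-en-1-yl]benzyl}dihydrofuran-2(3H)-one | COc1cc(C[C@H]2C(=O)OC[C@@H]2Cc2cc(OC)c(OCc3ccccc3)c(/C=C/CB3OC(C)(C)C(C)(C)O3)c2)ccc1OCc1ccccc1
F7 | step 8 | 4-(benzyloxy)-3-methoxybenzaldehyde | COc1cc(C=O)ccc1OCc1ccccc1
F8 | step 9 | triol from 22 (vinyl group converted to 1,2-dihydroxyethyl; both epimers at the new carbinol; other centres as in 22) | COc1cc(C[C@H]2C(=O)OC[C@@H]2Cc2cc(OC)c(OCc3ccccc3)c([C@H](C(O)CO)[C@@H](O)c3ccc(OCc4ccccc4)c(OC)c3)c2)ccc1OCc1ccccc1
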